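The easy step comes first: the blue and red runs, with [L] at 0.29 M and 0.65 M, read alike in percent. At 1.50 h, Z stands at 39.4% and 38.4%, so we read our flask, with [L] at 0.43 M, off the same curves.

| flask | L | remark | time |
|---|---|---|---|
| blue | 0.29 M | run made earlier |  |
| red | 0.65 M | run made earlier |  |
| flask | 0.43 M |  | 5.0 h |

| run | time / h | Z / % | Q / % | L / % |
|---|---|---|---|---|
| blue | 0.833 | 38.9 | 10.3 | 3.5 |
| blue | 1.50 | 39.4 | 3.7 | 1.5 |
| blue | 2.50 | 34.7 | 1.4 | 1.2 |
| blue | 3.00 | 31.6 | 3.0 | 1.2 |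
| blue | 4.00 | 28.3 | 2.5 | 0.6 |
| blue | 5.00 | 24.6 | 1.2 | 0.4 |
| blue | 6.00 | 22.8 | 1.2 | 0.7 |
| red | 0.500 | 35.8 | 21.2 | 5.6 |
| red | 0.667 | 39.5 | 15.1 | 4.0 |
| red | 1.00 | 40.3 | 8.3 | 2.7 |
| red | 1.50 | 38.4 | 4.7 | 1.4 |
| red | 2.50 | 35.0 | 2.9 | 0.8 |
| red | 4.00 | 28.4 | 1.3 | 0.3 |
| red | 6.00 | 21.4 | 1.5 | 1.3 |

(each reading ± 0.5 percentage points)

1. share of Z in Z plus Q at 10 s
2. share of Z in Z plus Q at 8.0 min
3. share of Z in Z plus Q at 5.0 h

- steps thought possible: L <-> Q; L <-> Z; L <-> X; Q -> G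

For 5.0 h, the blue run at 5.00 h has Z 24.6% and Q 1.2%, a share of 95.3%. That is the weak link: a single reading of Q there carries a scatter of 0.5 percentage points on 1.2%. So from 2.50 h on we take Q to follow Z in a fixed ratio, a quasi-steady state, and we sum both runs. This gives the tail ratio, summed Q over summed Z in the readings from that time on, a reading of 0.0661. Our share at 5.0 h is therefore 93.8%.

The forecast says 35%, 41% and 94%; of the earliest time it says “At 10 s, the share is essentially the kinetic ratio, about 35%.”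

The flask gives 28.0%, 36.5% and 93.2%, so the forecast is 7 points too high at 10 s and within tolerance at the other two times.

    L ⇌ Q (K = 3.20, k = 0.00310 s⁻¹)
    L ⇌ Z (K = 16.0, k = 0.00120 s⁻¹)
    L ⇌ X (K = 56.0, k = 3.20 × 10⁻⁴ s⁻¹)
    Q → G (k = 4.50 × 10⁻⁴ s⁻¹)

At the start, L fed Q and Z with forward rates 2.6 to one, and the flask had as much Z as Q at 0.306 h. By 2.50 h, with L at 1.13% and Q at 2.60%, Q kept draining to G while Z fell from 34.3% to 24.8% at 5.00 h. Our ratio puts Q at 1.64% beside that Z, and the flask holds 1.81%.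

In the neighbour flask at 1.1 M, the same ratio gives at 5.0 h a share of 93.8% and, on its Z of 24.8%, Q at 1.64%. The computed values are 93.2% and 1.81%.

The readings stem from a simulated flask with made-up constants; noise was put on by code.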